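The data were computed for substances that don't exist; scatter was added.

Stopping the flask near its peak, not at the allowed 30 h, is the choice the earlier runs point to, since elm stood at 66.9% target after 6.00 h and at 40.8% after 30.0 h.

in all of them: substrate 0.80 M

| flask | capture agent | catalyst | remark | time |
|---|---|---|---|---|
| ash | 0.080 M | 3 mM | run made earlier |  |
| elm | 0.080 M | 4.6 mM | run made earlier |  |
| flask | 0.0800 M | 6.1 mM |  | 30 h |

- ash (time / h: target / %, substrate / %): 1.33: 13.6, 43.8; 2.50: 31.2, 21.0; 4.00: 49.2, 8.5; 6.00: 60.2, 1.8; 10.0: 59.3, 0; 20.0: 44.5, 0.1; 30.0: 40.7, 0.2
- elm (time / h: target / %, substrate / %): 1.33: 18.9, 43.9; 2.50: 40.9, 21.3; 4.00: 59.0, 9.1; 6.00: 66.9, 2.2; 10.0: 59.7, 0.1; 20.0: 43.7, 0.1; 30.0: 40.8, 0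

(each reading ± 0.3 percentage points)

- time up to 30 h at which target stands highest
- the amount of target, in percent of the substrate charged, at that time

- on the list of suspects stand: substrate -> open intermediate; catalyst + open intermediate -> catalyst + target; open intermediate + capture agent -> trapped intermediate; target <-> isomer of the product

The first rung of the ladder is the loss of substrate, which does not follow catalyst in these runs: ash and elm read 21.0% and 21.3% at 2.50 h, and ash gives a half-life of 1.13 h. Substrate in the flask should therefore also be down to a few percent by 6.00 h.

The next rung is the open intermediate, the pool that catalyst empties into target. At 1.33 h, elm holds 18.9% target and ash 13.6%, from the same substrate loss, and the highest readings follow: 60.2% in ash, 66.9% in elm.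

On the last rung, with substrate near zero, ash target falls by 15 percentage points from 10.0 h to 20.0 h, then by 3.8 points to 30.0 h, so the suspected exchange with the isomer of the product is levelling out. Ash and elm read alike at 30.0 h at different catalyst charges, and the mean of these two readings gives the late level, the target still standing at that time while it is relaxing, 40.8%.

My own reckoning keeps that late level for the flask at 30.0 h and places its peak near 6.00 h or slightly earlier, above the elm reading but under 73.6%, which is elm plus the whole gain from ash to elm.

The forecast says 69% (from 67% to 72%) at 5.2 h (from 4.5 h to 6 h), noting that “faster catalysis may also lose slightly less to capture”.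

The simulation gives 68.7% at 5.68 h, inside both ranges.

    substrate → open intermediate (k = 0.0103 /min)
    catalyst + open intermediate → catalyst + target (k = 2.21 /M/min)
    open intermediate + capture agent → trapped intermediate (k = 0.00330 /M/min)
    target ⇌ isomer of the product (K = 1.44, k = 0.00154 /min)

At 30.0 h this flask holds 41.1% target, close to the late level of 40.8%. The exchange with the isomer of the product makes much of the gap: without it, the highest target in this flask goes from 68.7% to 98.2%. The forecast would fail if the peak left its range, and less catalyst does that: the neighbour flask with 0.0037 M of catalyst peaks at 64.4%. That neighbour's target still ends at 40.9%, close to the late level of 40.8%.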